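Ubiquinol-6 is cut at C1'–C2' and at C3'–CH3 of the hexaprenyl chain, numbered from the benzylic carbon C1'. The route exploits the E-trisubstituted C2'=C3' alkene, which carries its methyl group on C3' and hangs on the fully substituted benzene ring through the C1' methylene. In one flask a terminal alkyne is methylaluminated syn and the E-alkenylalane is joined to a benzylic chloride by zerovalent nickel, which sets both bonds and the alkene geometry. The precursors are the all-E C28 pentaenyne, built from farnesyl and geranyl units by sulfone alkylation and propargylation, and chloromethylated tetramethoxytoluene. Oxidative demethylation and dithionite reduction then give the hydroquinone.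

Key step: step 9

Remark: the target has no stereocentre; three E alkenes come in with commercial E-configured 1 and 3, one is set in step 2 and one in step 9, and C9 of sulfones 7 and 8 is a transient racemic centre that step 5 erases.

Step 1
Reactants: 1 (2E,6E)-farnesyl bromide
Product: 2 (2E,6E)-farnesyl phenyl sulfone
Conditions: PhSO2Na, DMF, rt
Reagents that add atoms: sodium benzenesulfinate, [Na+].[O-]S(=O)c1ccccc1
Why: S-alkylation of the ambident sulfinate at the primary allylic carbon (SN2 displacement of bromide in a dipolar aprotic solvent) should give the allylic sulfone without touching the E alkenes.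

Step 2
Reactants: 3 geranyl acetate
Product: 4 (2E,6E)-8-hydroxy-3,7-dimethylocta-2,6-dien-1-yl acetate
Conditions: SeO2 (cat.), t-BuOOH, salicylic acid (cat.), CH2Cl2, rt
Reagents that add atoms: tert-butyl hydroperoxide, CC(C)(C)OO; selenium dioxide, O=[Se]=O (catalytic oxygen carrier)
Why: Riley allylic oxidation (ene reaction, then [2,3]-sigmatropic shift) should attack the electron-rich terminal alkene at its E methyl group, because the C2=C3 alkene is deactivated by the allylic acetoxy group, and the known E preference of this reaction sets the 6E geometry.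

Step 3
Reactants: 4 (2E,6E)-8-hydroxy-3,7-dimethylocta-2,6-dien-1-yl acetate
Product: 5 (2E,6E)-8-bromo-3,7-dimethylocta-2,6-dien-1-yl acetate
Conditions: CBr4, PPh3, CH2Cl2, 0 °C
Reagents that add atoms: tetrabromomethane, BrC(Br)(Br)Br
Why: Appel bromination converts the primary allylic alcohol into the bromide by SN2 attack on the alkoxyphosphonium ion under neutral conditions, which should leave the acetate and both E alkenes alone.

Step 4
Reactants: 2 (2E,6E)-farnesyl phenyl sulfone; 5 (2E,6E)-8-bromo-3,7-dimethylocta-2,6-dien-1-yl acetate
Product: 7 (2E,6E,10E,14E)-9-(benzenesulfonyl)-3,7,11,15,19-pentamethylicosa-2,6,10,14,18-pentaen-1-yl acetate (racemic at C9), via lithiated sulfone 6 (not isolated)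
Conditions: 2, n-BuLi, THF, −78 °C; then 5, −78 °C; NH4Cl quench at −78 °C
Reagents that add atoms: none
Why: Sulfone-anion alkylation: the α-sulfonyl allylic carbanion should attack the primary allylic bromide at the carbon bearing sulfur far faster at −78 °C than it attacks the acetate, and C9 forms as a racemate that step 5 erases.

Step 5
Reactants: 7 (2E,6E,10E,14E)-9-(benzenesulfonyl)-3,7,11,15,19-pentamethylicosa-2,6,10,14,18-pentaen-1-yl acetate
Product: 9 (2E,6E,10E,14E)-geranylfarnesol, via hydroxy sulfone 8 (not isolated)
Conditions: LiBHEt3 (5 equiv), THF, 0 °C; then PdCl2(dppp) (cat.), 0 °C to rt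
Reagents that add atoms: none
Why: LiBHEt3 first reduces the acetate to the lithium alkoxide, which zerovalent palladium does not ionise, and then delivers hydride to the less substituted terminus of the palladium allyl complex formed from the allylic sulfone (palladium-catalysed reductive desulfonylation), which should keep C10=C11 in place and E.

Step 6
Reactants: 9 (2E,6E,10E,14E)-geranylfarnesol
Product: 10 (2E,6E,10E,14E)-geranylfarnesyl bromide
Conditions: PBr3, Et2O, −10 to 0 °C
Reagents that add atoms: phosphorus tribromide, BrP(Br)Br
Why: PBr3 converts the primary allylic alcohol into the bromide by SN2 displacement of a phosphite leaving group at low temperature, the standard preparation of polyprenyl bromides without allylic transposition.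

Step 7
Reactants: 10 (2E,6E,10E,14E)-geranylfarnesyl bromide; 11 1-(trimethylsilyl)propyne
Product: 14 (5E,9E,13E,17E)-6,10,14,18,22-pentamethyltricosa-5,9,13,17,21-pentaen-1-yne, via lithiated silylpropyne 12 (not isolated), via C-silyl pentaenyne 13 (not isolated)
Conditions: 11, n-BuLi, THF, −78 to −20 °C; 10, −78 °C to rt; then K2CO3, MeOH, rt
Reagents that add atoms: none
Why: Deprotonated 1-(trimethylsilyl)propyne should react at its propargylic carbon with the primary allylic bromide by SN2 (the silyl group disfavours allene formation), and methanolysis of the C–Si bond then frees the terminal alkyne in the same flask.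

Step 8
Reactants: 15 2,3,4,5-tetramethoxytoluene
Product: 16 1-(chloromethyl)-2,3,4,5-tetramethoxy-6-methylbenzene
Conditions: (CH2O)n, conc. HCl, 40 °C
Reagents that add atoms: paraformaldehyde as formaldehyde, C=O; hydrogen chloride, Cl
Why: Blanc chloromethylation: protonated formaldehyde attacks the only free position of the electron-rich arene (electrophilic aromatic substitution) and the benzylic alcohol is converted into the chloride in situ.

Step 9
Reactants: 14 (5E,9E,13E,17E)-6,10,14,18,22-pentamethyltricosa-5,9,13,17,21-pentaen-1-yne; 17 trimethylaluminium; 16 1-(chloromethyl)-2,3,4,5-tetramethoxy-6-methylbenzene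
Product: 19 1-[(2E,6E,10E,14E,18E)-3,7,11,15,19,23-hexamethyltetracosa-2,6,10,14,18,22-hexaen-1-yl]-2,3,4,5-tetramethoxy-6-methylbenzene, via E-alkenyldimethylalane 18 (not isolated)
Conditions: 17 (2 equiv), Cp2ZrCl2 (0.25 equiv), ClCH2CH2Cl, 0 °C to rt; solvent and excess 17 removed in vacuo; then 16, NiCl2(PPh3)2 (cat.) pre-reduced with n-BuLi to zerovalent nickel, THF, rt
Reagents that add atoms: none
Why: Cp2ZrCl2 and Al(CH3)3 form a methylzirconium–aluminium species that adds CH3 and metal syn across the terminal alkyne, CH3 to the internal carbon (C3') and aluminium to the terminal carbon (C2'), giving the E-alkenyldimethylalane; zerovalent nickel then inserts into the benzylic C–Cl bond of 16, takes the alkenyl group from aluminium and forms C1'–C2' by reductive elimination with retention. The closest known reaction type is the Negishi zirconium-catalysed methylalumination of terminal alkynes, joined to the nickel-catalysed cross-coupling of alkenylalanes with benzylic chlorides. No ring is closed and no stereocentre is made; the only stereochemical element, the E geometry of C2'=C3', follows from the syn addition and from retention in transmetalation and reductive elimination. The step needs methyl delivery to the internal alkyne carbon, which the terminal alkyne with its unbranched propargylic CH2 secures, and chemoselectivity over the five remote trisubstituted alkenes, which are inert to methylalumination under these conditions. The electrophilic carbon is benzylic and sp3 and belongs to no allyl system, so no allylic transposition or geometric scrambling is possible, and removing excess Al(CH3)3 before the coupling suppresses methyl transfer to 16. The ring carries only methyl ethers, so no acidic or reducible group consumes the alane.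

Step 10
Reactants: 19 1-[(2E,6E,10E,14E,18E)-3,7,11,15,19,23-hexamethyltetracosa-2,6,10,14,18,22-hexaen-1-yl]-2,3,4,5-tetramethoxy-6-methylbenzene
Product: 20 ubiquinone-6
Conditions: (NH4)2Ce(NO3)6, MeCN/CH2Cl2/H2O, 0 °C
Reagents that add atoms: water, O
Why: Tetravalent cerium oxidises the electron-rich arene to its radical cation, water adds at C2 and C5 and two molecules of methanol leave (oxidative demethylation of a hydroquinone dimethyl ether), which should give the 2,3-dimethoxy para-quinone while the isolated alkenes stay untouched at 0 °C.

Step 11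
Reactants: 20 ubiquinone-6
Product: 21 ubiquinol-6
Conditions: Na2S2O4, Et2O/H2O (degassed), rt, under argon
Reagents that add atoms: none
Why: Dithionite transfers two electrons and two protons to the para-quinone (quinone-to-hydroquinone reduction) without affecting the isolated alkenes or the methyl ethers, and the air-sensitive product is kept under argon.

Compound list
1 | (2E,6E)-farnesyl bromide, (2E,6E)-1-bromo-3,7,11-trimethyldodeca-2,6,10-triene | BrC/C=C(\C)CC/C=C(\C)CCC=C(C)C | starting material
2 | (2E,6E)-farnesyl phenyl sulfone, {[(2E,6E)-3,7,11-trimethyldodeca-2,6,10-trien-1-yl]sulfonyl}benzene | O=S(=O)(C/C=C(\C)CC/C=C(\C)CCC=C(C)C)c1ccccc1 | intermediate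
3 | geranyl acetate | CC(=O)OC/C=C(\C)CCC=C(C)C | starting material
4 | (2E,6E)-8-hydroxy-3,7-dimethylocta-2,6-dien-1-yl acetate | CC(=O)OC/C=C(\C)CC/C=C(\C)CO | intermediate
5 | (2E,6E)-8-bromo-3,7-dimethylocta-2,6-dien-1-yl acetate | CC(=O)OC/C=C(\C)CC/C=C(\C)CBr | intermediate
6 | [(2E,6E)-1-(benzenesulfonyl)-3,7,11-trimethyldodeca-2,6,10-trien-1-yl]lithium | [Li]C(/C=C(\C)CC/C=C(\C)CCC=C(C)C)S(=O)(=O)c1ccccc1 | intermediate (not isolated)
7 | (2E,6E,10E,14E)-9-(benzenesulfonyl)-3,7,11,15,19-pentamethylicosa-2,6,10,14,18-pentaen-1-yl acetate, racemic at C9 | CC(=O)OC/C=C(\C)CC/C=C(\C)CC(/C=C(\C)CC/C=C(\C)CCC=C(C)C)S(=O)(=O)c1ccccc1 | intermediate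
8 | (2E,6E,10E,14E)-9-(benzenesulfonyl)-3,7,11,15,19-pentamethylicosa-2,6,10,14,18-pentaen-1-ol, racemic at C9, formed as its lithium alkoxide | OC/C=C(\C)CC/C=C(\C)CC(/C=C(\C)CC/C=C(\C)CCC=C(C)C)S(=O)(=O)c1ccccc1 | intermediate (not isolated)
9 | (2E,6E,10E,14E)-geranylfarnesol, (2E,6E,10E,14E)-3,7,11,15,19-pentamethylicosa-2,6,10,14,18-pentaen-1-ol | OC/C=C(\C)CC/C=C(\C)CC/C=C(\C)CC/C=C(\C)CCC=C(C)C | intermediate
10 | (2E,6E,10E,14E)-geranylfarnesyl bromide, (2E,6E,10E,14E)-1-bromo-3,7,11,15,19-pentamethylicosa-2,6,10,14,18-pentaene | BrC/C=C(\C)CC/C=C(\C)CC/C=C(\C)CC/C=C(\C)CCC=C(C)C | intermediate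
11 | 1-(trimethylsilyl)propyne | CC#C[Si](C)(C)C | starting material
12 | [3-(trimethylsilyl)prop-2-yn-1-yl]lithium | [Li]CC#C[Si](C)(C)C | intermediate (not isolated)
13 | trimethyl[(5E,9E,13E,17E)-6,10,14,18,22-pentamethyltricosa-5,9,13,17,21-pentaen-1-yn-1-yl]silane | C[Si](C)(C)C#CCC/C=C(\C)CC/C=C(\C)CC/C=C(\C)CC/C=C(\C)CCC=C(C)C | intermediate (not isolated)
14 | (5E,9E,13E,17E)-6,10,14,18,22-pentamethyltricosa-5,9,13,17,21-pentaen-1-yne | C#CCC/C=C(\C)CC/C=C(\C)CC/C=C(\C)CC/C=C(\C)CCC=C(C)C | intermediate
15 | 2,3,4,5-tetramethoxytoluene | COc1cc(C)c(OC)c(OC)c1OC | starting material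
16 | 1-(chloromethyl)-2,3,4,5-tetramethoxy-6-methylbenzene | COc1c(OC)c(C)c(CCl)c(OC)c1OC | intermediate
17 | trimethylaluminium | C[Al](C)C | starting material
18 | [(1E,5E,9E,13E,17E)-2,6,10,14,18,22-hexamethyltricosa-1,5,9,13,17,21-hexaen-1-yl]dimethylalumane | C[Al](C)/C=C(\C)CC/C=C(\C)CC/C=C(\C)CC/C=C(\C)CC/C=C(\C)CCC=C(C)C | intermediate (not isolated)
19 | 1-[(2E,6E,10E,14E,18E)-3,7,11,15,19,23-hexamethyltetracosa-2,6,10,14,18,22-hexaen-1-yl]-2,3,4,5-tetramethoxy-6-methylbenzene | COc1c(OC)c(C)c(C/C=C(\C)CC/C=C(\C)CC/C=C(\C)CC/C=C(\C)CC/C=C(\C)CCC=C(C)C)c(OC)c1OC | intermediate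
20 | ubiquinone-6, 2-[(2E,6E,10E,14E,18E)-3,7,11,15,19,23-hexamethyltetracosa-2,6,10,14,18,22-hexaen-1-yl]-5,6-dimethoxy-3-methylcyclohexa-2,5-diene-1,4-dione | COC1=C(OC)C(=O)C(C/C=C(\C)CC/C=C(\C)CC/C=C(\C)CC/C=C(\C)CC/C=C(\C)CCC=C(C)C)=C(C)C1=O | intermediate
21 | ubiquinol-6, 2-[(2E,6E,10E,14E,18E)-3,7,11,15,19,23-hexamethyltetracosa-2,6,10,14,18,22-hexaen-1-yl]-5,6-dimethoxy-3-methylbenzene-1,4-diol | COc1c(O)c(C)c(C/C=C(\C)CC/C=C(\C)CC/C=C(\C)CC/C=C(\C)CC/C=C(\C)CCC=C(C)C)c(O)c1OC | target

Total step count: 11.
Longest linear sequence: 9 steps (3 to 21 through steps 2, 3, 4, 5, 6, 7, 9, 10 and 11).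

Steps most likely to fail

Step 9. The methylalumination may stop short or place aluminium partly on the internal carbon. In the coupling the benzylic nickel species may take up methyl from residual alane or homocouple, so that isomers travel on with a chain that is hard to purify. The fallback sets out from 14 (with 17) and 16 and comes back at 19. Alane 18 is quenched with I2 in THF at −30 °C to give (1E,5E,9E,13E,17E)-1-iodo-2,6,10,14,18,22-hexamethyltricosa-1,5,9,13,17,21-hexaene F1, which is purified free of aluminium. Separately, 16 is turned by zinc dust and LiCl in THF into chlorido[(2,3,4,5-tetramethoxy-6-methylphenyl)methyl]zinc F2. F1 and F2 are then joined with Pd(PPh3)4 as the source of zerovalent palladium (Negishi coupling, retention at the alkenyl carbon) to give 19. The polarity of the coupling is inverted and the carbometalation is separated from the C1'–C2' bond formation, while the same two bonds are made.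

Step 10. Water may add to the arene radical cation at a neighbouring pair of methoxy-bearing carbons, leading to an ortho-quinone, or the oxidant may attack the electron-rich chain alkenes. The fallback sets out from 16 and comes back at 20. 16 is oxidised with (NH4)2Ce(NO3)6 in MeCN/H2O at 0 °C to 2-(chloromethyl)-5,6-dimethoxy-3-methylcyclohexa-2,5-diene-1,4-dione F3, which is freed from any isomeric quinone by crystallisation while the material is still cheap. F3 then takes the place of 16 in the zerovalent-nickel coupling with alane 18, a known coupling of alkenylalanes with chloromethyl quinones. This should give 20 directly and removes the oxidation from the polyene stage.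

Step 5. Hydride may be delivered to the tertiary terminus of the palladium allyl complex (migration of C10=C11), or the complex may lose its E geometry. The allylic C1–O bond may also be hydrogenolysed if acetate cleavage is not complete before the catalyst is added. The fallback sets out from 7 and comes back at 9. 7 is deacetylated with K2CO3 in MeOH and hydroxy sulfone 8 is isolated. Its C–S bond is then cleaved with lithium in ethylamine at −78 °C, a dissolving-metal desulfonylation by electron transfer that has no palladium allyl intermediate and leaves the allylic alkoxide alone, to give 9. No compound outside the list arises (F0).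

Further compounds
F1 | step 9 | (1E,5E,9E,13E,17E)-1-iodo-2,6,10,14,18,22-hexamethyltricosa-1,5,9,13,17,21-hexaene | I/C=C(\C)CC/C=C(\C)CC/C=C(\C)CC/C=C(\C)CC/C=C(\C)CCC=C(C)C
F2 | step 9 | chlorido[(2,3,4,5-tetramethoxy-6-methylphenyl)methyl]zinc | COc1c(OC)c(C)c(C[Zn]Cl)c(OC)c1OC
F3 | step 10 | 2-(chloromethyl)-5,6-dimethoxy-3-methylcyclohexa-2,5-diene-1,4-dione | COC1=C(OC)C(=O)C(CCl)=C(C)C1=O
F0 | step 5 | none | none
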